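Ring A is cut into a four-carbon vinylketene and a two-carbon alkynyl ether. The flavone carries three adjacent groups on ring A: O1 on C8a, the butenolide on C8 and methoxy on C7. A ketene carbon and the two carbons of a lactone-bearing methoxyalkyne map exactly onto C8a, C8 and C7. One operation (Wolff rearrangement, (2+2) addition, four-electron ring opening, six-electron closure) forms C8a–C8, C7–C6 and C8a–C4a and closes ring A as a salicylate. The arene is built around the existing C8–butenolide bond, so no coupling on a hindered arene is needed. The precursors are an ester-bearing diazo enone and a methoxyethynyl butenolide; ring C is closed afterwards from the ester carbon.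

Key step: step 5

Remark: ring atoms are numbered as in 4H-chromen-4-one (O1, C2 to C4, C4a, C5 to C8, C8a); the target has no stereocentre, and compounds 2, 12 and 14 are racemic, short-lived intermediates.

Step 1
Reactants: 1 5,5-dimethylfuran-2(5H)-one
Product: 3 3-bromo-5,5-dimethylfuran-2(5H)-one, via trans-dibromide 2 (not isolated)
Conditions: Br2, CH2Cl2, 0 °C to 40 °C; then Et3N, 0 °C to rt
Reagents that add atoms: bromine, BrBr
Why: Anti addition of bromine to the lactone alkene followed by amine-induced loss of HBr (bromination–dehydrobromination) removes the acidic C3 proton together with the C4 bromide, so bromine stays on C3 and the two transient stereocentres of 2 disappear again.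

Step 2
Reactants: 4 chloroacetaldehyde dimethyl acetal (2-chloro-1,1-dimethoxyethane)
Product: 6 tributyl(methoxyethynyl)stannane, via lithium methoxyacetylide 5 (not isolated)
Conditions: Et2NH, n-BuLi, THF, 0 °C (gives LiNEt2, 3.1 equiv); 4, 0 °C to rt; then Bu3SnCl, −78 °C to rt; distillation
Reagents that add atoms: tributyltin chloride, CCCC[Sn](Cl)(CCCC)CCCC; n-butyllithium, [Li]CCCC (lithium of intermediate 5 only)
Why: Lithium diethylamide removes methanol and hydrogen chloride from the chloroacetal in two successive eliminations and metalates the alkyne terminus, so the volatile methoxyacetylene is never handled, and the acetylide is then stannylated at carbon (elimination, then stannylation of a lithium acetylide).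

Step 3
Reactants: 3 3-bromo-5,5-dimethylfuran-2(5H)-one; 6 tributyl(methoxyethynyl)stannane
Product: 7 3-(methoxyethynyl)-5,5-dimethylfuran-2(5H)-one
Conditions: Pd2(dba)3 (2.5 mol %), AsPh3 (20 mol %), THF, 50 °C; chromatography on Et3N-deactivated silica
Reagents that add atoms: none
Why: Stille coupling of an alpha-bromo enoate with an alkynylstannane, whose alkynyl group transfers from tin faster than butyl, proceeds under neutral conditions that spare the acid-sensitive ynol ether and the lactone, and a methyl ynol ether has no beta hydrogen for retro-ene loss on warming.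

Step 4
Reactants: 8 methyl (E)-4-oxopent-2-enoate
Product: 10 methyl (E)-5-diazo-4-oxopent-2-enoate, via trifluoroacetyl diketone 9 (not isolated)
Conditions: 8 added to LiN(SiMe3)2 (1.1 equiv), THF, −78 °C; CF3CO2CH2CF3, −78 °C; aqueous HCl work-up; then p-ABSA, Et3N, H2O (1 equiv), MeCN, rt; product kept cold and dark and used at once
Reagents that add atoms: 4-acetamidobenzenesulfonyl azide (p-ABSA), CC(=O)Nc1ccc(cc1)S(=O)(=O)N=[N+]=[N-]; 2,2,2-trifluoroethyl trifluoroacetate, O=C(OCC(F)(F)F)C(F)(F)F (trifluoroacetyl group of intermediate 9 only)
Why: Detrifluoroacetylative (Regitz-type) diazo transfer works here because the methyl group is the only enolisable position, the trifluoroacetyl group activates that carbon for azide transfer and leaves on the sulfonamide, and the method avoids an acid chloride plus diazomethane, which would add to the electron-poor alkene.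

Step 5
Reactants: 10 methyl (E)-5-diazo-4-oxopent-2-enoate (1.3 equiv); 7 3-(methoxyethynyl)-5,5-dimethylfuran-2(5H)-one
Product: 15 methyl 3-(5,5-dimethyl-2-oxo-2,5-dihydrofuran-3-yl)-2-hydroxy-4-methoxybenzoate, via vinylketene 11 (not isolated), via vinylcyclobutenone 12 (not isolated), via dienylketene 13 (not isolated), via cyclohexadienone 14 (not isolated)
Conditions: hν (medium-pressure Hg lamp, Pyrex filter, >300 nm), degassed ClCH2CH2Cl, rt; then 80 °C in the dark
Reagents that add atoms: none
Why: Light expels N2 from 10 and the alkenyl group migrates to the former diazo carbon (Wolff rearrangement, which also sets the C5–C6 bond), giving vinylketene 11. The electrophilic ketene carbon (future C8a) bonds to the alkyne carbon beta to oxygen, the nucleophilic carbon that carries the lactone (C8), and the ketene alpha carbon (C6) bonds to the methoxy-bearing carbon (C7) in a (2+2) cycloaddition to vinylcyclobutenone 12. Four-electron electrocyclic opening of 12 (under light or on warming) gives dienylketene 13, and six-electron electrocyclic closure between the ketene carbon and the ester-bearing terminus forms C8a–C4a and ring A, after which cyclohexadienone 14 enolises to the hydrogen-bonded phenol 15. The closest known reaction type is the benzannulation of photochemically generated vinylketenes with alkoxy- or siloxyalkynes to 2-substituted resorcinol monoethers (Danheiser benzannulation). No stereocentre remains, because the sp3 carbons of 12 and 14 become aromatic carbons. The selectivity required is the regiochemistry of the (2+2) step, which the donor polarisation of the ynol ether secures because the lactone carbonyl is only cross-conjugated with the alkyne; irradiation above 300 nm excites the diazo enone and not the butenolide, and the E ester sits on the outside of the closing triene.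

Step 6
Reactants: 15 methyl 3-(5,5-dimethyl-2-oxo-2,5-dihydrofuran-3-yl)-2-hydroxy-4-methoxybenzoate
Product: 17 3-(5,5-dimethyl-2-oxo-2,5-dihydrofuran-3-yl)-2-hydroxy-4-methoxybenzoic acid, via ring-opened hydroxy diacid 16 (not isolated)
Conditions: LiOH, THF/MeOH/H2O, 50 °C; then 1 M HCl to pH 1, rt
Reagents that add atoms: lithium hydroxide, [Li+].[OH-] (oxygen of the new carboxyl OH)
Why: Ester saponification cleaves the methyl salicylate, and although hydroxide is expected to open the butenolide as well, the Z hydroxy acid 16 holds its carboxyl group and its gem-dimethyl carbinol cis and should re-lactonise spontaneously on acidification.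

Step 7
Reactants: 17 3-(5,5-dimethyl-2-oxo-2,5-dihydrofuran-3-yl)-2-hydroxy-4-methoxybenzoic acid
Product: 18 3-[3-(1H-benzotriazol-1-ylcarbonyl)-2-hydroxy-6-methoxyphenyl]-5,5-dimethylfuran-2(5H)-one
Conditions: SOCl2 (1.1 equiv), 1H-benzotriazole (4 equiv), CH2Cl2, rt
Reagents that add atoms: 1H-benzotriazole, c1ccc2[nH]nnc2c1
Why: Carboxyl activation as an N-acylbenzotriazole with thionyl chloride and excess benzotriazole is mild and tolerates an unprotected ortho hydroxyl group, which here is hydrogen-bonded and flanked on both sides, and it leaves the lactone and the aryl ether untouched.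

Step 8
Reactants: 18 3-[3-(1H-benzotriazol-1-ylcarbonyl)-2-hydroxy-6-methoxyphenyl]-5,5-dimethylfuran-2(5H)-one; 19 acetophenone (2 equiv)
Product: 21 8-(5,5-dimethyl-2-oxo-2,5-dihydrofuran-3-yl)-7-methoxy-2-phenyl-4H-chromen-4-one, via diketone 20 (not isolated)
Conditions: MgBr2·OEt2 (2.5 equiv), i-Pr2NEt (3 equiv), CH2Cl2, rt; 1 M HCl wash; then H2SO4 (cat.), AcOH, 60 °C
Reagents that add atoms: none
Why: Soft enolisation of acetophenone by the magnesium salt and a tertiary amine followed by C-acylation with the acylbenzotriazole is a crossed Claisen-type condensation that exposes the butenolide to no strong base or free carbanion, and the 2-hydroxyaryl 1,3-diketone 20 then undergoes the classical acid-catalysed cyclodehydration (phenol oxygen onto the benzoyl carbonyl, loss of water) that closes ring C.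

Compound list
1 | 5,5-dimethylfuran-2(5H)-one | CC1(C)C=CC(=O)O1 | starting material
2 | trans-3,4-dibromo-5,5-dimethyldihydrofuran-2(3H)-one (racemic, 3R,4R enantiomer drawn; not isolated) | CC1(C)OC(=O)[C@@H](Br)[C@@H]1Br | intermediate
3 | 3-bromo-5,5-dimethylfuran-2(5H)-one | CC1(C)C=C(Br)C(=O)O1 | intermediate
4 | chloroacetaldehyde dimethyl acetal (2-chloro-1,1-dimethoxyethane) | COC(CCl)OC | starting material
5 | lithium methoxyacetylide (not isolated) | [Li]C#COC | intermediate
6 | tributyl(methoxyethynyl)stannane | CCCC[Sn](CCCC)(CCCC)C#COC | intermediate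
7 | 3-(methoxyethynyl)-5,5-dimethylfuran-2(5H)-one | COC#CC1=CC(C)(C)OC1=O | intermediate
8 | methyl (E)-4-oxopent-2-enoate | COC(=O)/C=C/C(C)=O | starting material
9 | methyl (E)-7,7,7-trifluoro-4,6-dioxohept-2-enoate (trifluoroacetyl diketone; not isolated) | COC(=O)/C=C/C(=O)CC(=O)C(F)(F)F | intermediate
10 | methyl (E)-5-diazo-4-oxopent-2-enoate | COC(=O)/C=C/C(=O)C=[N+]=[N-] | intermediate
11 | methyl (2E)-5-oxopenta-2,4-dienoate (vinylketene; not isolated) | COC(=O)/C=C/C=C=O | intermediate
12 | methyl (E)-3-[3-(5,5-dimethyl-2-oxo-2,5-dihydrofuran-3-yl)-2-methoxy-4-oxocyclobut-2-en-1-yl]prop-2-enoate (racemic; not isolated) | COC(=O)/C=C/C1C(OC)=C(C2=CC(C)(C)OC2=O)C1=O | intermediate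
13 | methyl (2E,4E)-6-(5,5-dimethyl-2-oxo-2,5-dihydrofuran-3-yl)-5-methoxy-7-oxohepta-2,4,6-trienoate (dienylketene, C3 and the ketene carbon cis across C4=C5; not isolated) | COC(=O)/C=C/C=C(/OC)C(=C=O)C1=CC(C)(C)OC1=O | intermediate
14 | methyl 5-(5,5-dimethyl-2-oxo-2,5-dihydrofuran-3-yl)-4-methoxy-6-oxocyclohexa-2,4-diene-1-carboxylate (racemic; not isolated) | COC(=O)C1C=CC(OC)=C(C2=CC(C)(C)OC2=O)C1=O | intermediate
15 | methyl 3-(5,5-dimethyl-2-oxo-2,5-dihydrofuran-3-yl)-2-hydroxy-4-methoxybenzoate | COC(=O)c1ccc(OC)c(C2=CC(C)(C)OC2=O)c1O | intermediate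
16 | 3-[(1Z)-1-carboxy-3-hydroxy-3-methylbut-1-en-1-yl]-2-hydroxy-4-methoxybenzoic acid (ring-opened hydroxy diacid, present as its lithium salt until acidification; not isolated) | OC(=O)c1ccc(OC)c(/C(C(=O)O)=C/C(C)(C)O)c1O | intermediate
17 | 3-(5,5-dimethyl-2-oxo-2,5-dihydrofuran-3-yl)-2-hydroxy-4-methoxybenzoic acid | OC(=O)c1ccc(OC)c(C2=CC(C)(C)OC2=O)c1O | intermediate
18 | 3-[3-(1H-benzotriazol-1-ylcarbonyl)-2-hydroxy-6-methoxyphenyl]-5,5-dimethylfuran-2(5H)-one | O=C(c1ccc(OC)c(C2=CC(C)(C)OC2=O)c1O)n1nnc2ccccc21 | intermediate
19 | acetophenone | CC(=O)c1ccccc1 | starting material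
20 | 1-[3-(5,5-dimethyl-2-oxo-2,5-dihydrofuran-3-yl)-2-hydroxy-4-methoxyphenyl]-3-phenylpropane-1,3-dione (not isolated) | O=C(CC(=O)c1ccccc1)c1ccc(OC)c(C2=CC(C)(C)OC2=O)c1O | intermediate
21 | 8-(5,5-dimethyl-2-oxo-2,5-dihydrofuran-3-yl)-7-methoxy-2-phenyl-4H-chromen-4-one | COc1ccc2c(=O)cc(-c3ccccc3)oc2c1C1=CC(C)(C)OC1=O | target

Total step count: 8 steps.
Longest linear sequence: 6 steps (steps 1, 3, 5, 6, 7, 8; the branch through step 2 is equally long).

Steps most likely to fail

1. Step 5. The ketene may be lost to dimerisation or to stray nucleophiles before the ynol ether captures it, because the alkyne is attenuated by its sp2 neighbour and shielded by the lactone. Photochemical side reactions of the conjugated lactone or incomplete opening of the cyclobutenone could also erode the conversion. The fallback sets out from bromide 3 and builds the arene conventionally. Suzuki coupling of 3 with commercial (2,6-dimethoxyphenyl)boronic acid (Pd(OAc)2, SPhos, K3PO4, toluene/water, 80 °C) should give 3-(2,6-dimethoxyphenyl)-5,5-dimethylfuran-2(5H)-one F1. Friedel–Crafts acetylation (acetyl chloride, AlCl3, CH2Cl2, 0 °C) is directed ortho to one methoxy group and para to the other and should give 3-(3-acetyl-2,6-dimethoxyphenyl)-5,5-dimethylfuran-2(5H)-one F2. BCl3 (CH2Cl2, −78 to 0 °C) should cleave only the methoxy group chelated to the acetyl carbonyl, giving 3-(3-acetyl-2-hydroxy-6-methoxyphenyl)-5,5-dimethylfuran-2(5H)-one F3. Its dianion (LiN(SiMe3)2, THF, −78 °C) is C-benzoylated with benzoyl chloride, which is far more electrophilic than the lactone, and this returns to the route at diketone 20 for the acid cyclodehydration of step 8.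

2. Step 3. Transmetalation from tin may be too slow at a temperature the ynol ether tolerates, so that hydration or oligomerisation of the electron-rich alkyne and protodestannylation take over. The fallback sets out from stannane 6 and bromide 3 and changes the metal that delivers the alkyne. Tin–lithium exchange of 6 (n-BuLi, THF, −78 °C) regenerates amine-free lithium methoxyacetylide 5, and ZnCl2 converts it into chloro(methoxyethynyl)zinc F4. Negishi coupling of F4 with 3 (Pd(PPh3)4, THF, rt) then returns to the route at alkynyl ether 7.

3. Step 4. The lithium enolate or the trifluoroacetyl diketone may add in Michael fashion to the doubly activated alkene of another molecule, and the product may slowly consume itself by dipolar cycloaddition on standing. The fallback sets out from ketone 8 and avoids any enolate. Bromination at the methyl group (CuBr2, EtOAc/CHCl3, reflux) should give methyl (E)-5-bromo-4-oxopent-2-enoate F5. Treatment with N,N'-ditosylhydrazine and DBU (THF, 0 °C), a known way to turn bromoacetyl into diazoacetyl compounds, returns to the route at diazo enone 10.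

Further compounds
F1 | step 5 | 3-(2,6-dimethoxyphenyl)-5,5-dimethylfuran-2(5H)-one | COc1cccc(OC)c1C1=CC(C)(C)OC1=O
F2 | step 5 | 3-(3-acetyl-2,6-dimethoxyphenyl)-5,5-dimethylfuran-2(5H)-one | CC(=O)c1ccc(OC)c(C2=CC(C)(C)OC2=O)c1OC
F3 | step 5 | 3-(3-acetyl-2-hydroxy-6-methoxyphenyl)-5,5-dimethylfuran-2(5H)-one | CC(=O)c1ccc(OC)c(C2=CC(C)(C)OC2=O)c1O
F4 | step 3 | chloro(methoxyethynyl)zinc | COC#C[Zn]Cl
F5 | step 4 | methyl (E)-5-bromo-4-oxopent-2-enoate | COC(=O)/C=C/C(=O)CBr
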